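## Structural features

The target is an achiral diaryl ether. Ring A is a benzene with a pentyl chain at a1, hydroxyls at a3 and a5, and the bridging oxygen at a6. Ring B carries that oxygen at b1, a methoxy group at b3, a pentanoyl group at b5 and a carboxyl at b6. There is no stereocentre, so no stereocentres adjoin and the problem is purely one of regiochemistry on two benzene rings. The fragile parts are the 2-acylbenzoic acid unit (b5/b6), which equilibrates with its ring-closed 3-hydroxyphthalide form and whose ketone is enolisable and reducible, and the trioxygenated ring A, which oxidises easily once its hydroxyls are free. The real difficulty is twofold: the ether joins a6 (flanked by the a1 pentyl and the a5 oxygen) to b1 (flanked by the b6 carboxyl), and ring B has three contiguous substituents b5, b6, b1. The key step uses the fact that b1 and b6 are neighbours bearing aryloxy and carboxyl, which is the two-carbon unit of a 3-aryloxypropiolate. The remaining carbons b2 to b5, with oxygen on b3 para to b6 and the acyl group on b5, map onto a 2-silyloxy-1,3-diene with a masked acyl group at one terminus. Ring B can therefore be grown by cycloaddition onto an a6–O–b1 bond that already exists, with a two-carbon bridge lost afterwards.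

## Logic of the disconnections

25 to 24: three O–CH2Ph bonds are cut, the two phenol ethers on ring A and the ester on the b6 carboxyl. All acidic hydroxyls are then released together in one neutral, reductive operation at the very end, so the oxidation-prone ring A and the keto acid never pass through a basic or oxidising step and no separate ester hydrolysis is needed. The forward step must stop before the aryl ketone is reduced and needs a sulfur-free substrate, so the ketone must be unmasked first.

24 to 23: the side-chain carbonyl at b5 is traced back to a dithioketal (two C–S bonds). The acyl carbon has to pass through the ring-forming step as a non-electrophilic, non-enolisable, heat-stable quaternary centre, and the same dithiane is the acyl-anion equivalent that attaches the chain to the ring. The forward hydrolysis must spare benzyl groups and the electron-rich ring A, which calls for alkylative and not oxidative cleavage.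

23 to 21: the O–CH3 bond at b3 is cut back to the O–Si bond, because the b3 oxygen arrives as a silyl enol ether oxygen. Desilylation and methylation can share one flask. The forward step requires that the b3 phenoxide be the only nucleophile present, which holds because every other hydroxyl is masked.

21 to 11 and 19 (key disconnection): bonds b1–b2 and b5–b6 are cut and an ethano bridge is restored between b2 and b5. This avoids making the hindered diaryl ether by coupling and places all four substituents of ring B in one event. The two fragments are of similar size and each is a few steps from cheap materials. The forward step needs a regioselective cycloaddition of a sluggish push-pull alkyne at a crowded diene terminus, and both partners must tolerate prolonged heating.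

11 to 8, then to 6 and 7: the C(sp)–C(carboxyl) bond is cut, the alkyne is traced to a dichlorovinyl ether, and the O–C(vinyl) bond is cut. An aryl ynol ether cannot be made by simple O-alkynylation; 7 supplies carbons b1 and b6 as a masked alkyne. The forward steps require that benzyl ethers survive n-BuLi at low temperature and that a hindered phenoxide add to dichloroacetylene generated in the flask.

6 to 4, to 2, to 1: the C–O bond at a6 is traced to a formyl group (aryl migration to oxygen), the a6–CHO bond is cut, and the two benzyl ethers are removed. The a6 oxygen is absent from 1, and a formyl group is the most dependable handle for that position. The forward formylation must go para to one ether and ortho to the chain, not between the two ethers, and the peracid step must favour aryl migration.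

19 to 17, to 13 and 14, and 13 to 12: the O–Si bond is cut (kinetic enolate), then the bond between the dithiane carbon and the ring (1,2-addition with carbonyl transposition), then the two C–S bonds. This reduces the diene to an aldehyde, a dithiol and a vinylogous ester. The forward steps require a hindered tertiary carbanion to add to a carbonyl in preference to removing a proton, and the enone to be deprotonated at the α' methylene only.

## Other disconnections considered

Alternative 1: Ring A is cut at a6–a1 and a4–a5. Ring B is kept intact but carried as the racemic phthalide A1, whose phenol oxygen is alkylated to give the aryloxymalonate A2.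
- Forward key step: NaOMe in MeOH would add the carbanion of A2 to the β-carbon of enone A3 (bond a6–a1). The methyl ketone enolate would then close onto one malonate ester (bond a4–a5) to give the cyclohexane-1,3-dione A4 as a diastereomer mixture. Ester cleavage with decarboxylation and a dehydrogenation would then aromatise ring A, and the lactone would have to be opened and its carbinol oxidised to reach the keto acid.
- In its favour: this is the classical malonate–enone construction of 5-alkylresorcinols, with cheap reagents at moderate temperature. The aryloxy group is fixed at a6 by connectivity, which is better than the chosen plan, where regiochemistry rests on orbital control. Like the chosen plan it never forges the hindered aryl–O–aryl bond by coupling (equal).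
- Against it: the donor is a tertiary carbanion that must create a quaternary centre next to a branched carbon, so the Michael step is crowded and reversible. A4 is two oxidation levels and one carboxyl group away from an arene, and the dehydrogenation would have to be done on an electron-rich aryl ether. Ring B arrives with its ketone at the alcohol oxidation level, so a late oxidation of a hydroxy acid next to a resorcinol is required, and that calls for extra protection.
- Comparison: the ionic mechanism is milder than a pericyclic reaction at high temperature. The chosen plan delivers ring B at the correct oxidation level and needs three steps after ring formation. Here A1 needs its own synthesis and several operations follow A4, so the alternative is longer.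

Alternative 2: Ring B is cut at b5–b6 and b3–b4, the same ring as in the chosen plan but opened differently. Phenol 6 would be carried as the aryloxyglutaconate A5 and condensed with the monoketal ketone A6.
- Forward key step: under base, Knoevenagel condensation of the glutaconate methylene with the ketone carbonyl (b5–b6) and Dieckmann-type attack of the methyl carbon on the distal ester (b3–b4) would close ring B as the free phenol A7.
- In its favour: the chemistry is ionic and runs at moderate temperature, and regiochemistry is fixed by connectivity (better). No sulfur is introduced, so the final hydrogenolysis is not threatened by catalyst poisoning and the ketal falls to dilute acid (better). The b3 oxygen emerges as a free phenol ready for methylation (equal to the one-flask desilylation–methylation). It shares phenol 6 and has a comparable step count (equal).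
- Against it: ketones are poor Knoevenagel acceptors, and this one is enolisable and flanked by a fully substituted ketal carbon. The glutaconate anion is ambident. Alkoxide can add to the β-aryloxyacrylate unit of A5 and expel the phenoxide of 6, cleaving the ether bond the plan is meant to preserve. A6 needs selective monoprotection of a 2,3-dione.
- Comparison: both plans form b5–b6 next to the masked carbonyl, so neither escapes that congestion (equal). The cycloaddition is pulled forward by irreversible loss of ethylene, whereas the condensation is a chain of equilibria until the last dehydration.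

Alternative 3: Ring A is dissected into the α-diazo enone A8, built on phthalide A1, and benzyl ethynyl ether A9.
- Forward key step: irradiation of A8 would cause a Wolff rearrangement to a vinylketene (a1–a2), which would add A9 in a (2+2) sense (a2–a3 and a4–a5). The cyclobutenone would open to a dienylketene and close by six-electron electrocyclisation (a5–a6) to the phenol A10 after tautomerisation (Danheiser-type benzannulation).
- In its favour: it runs at ambient temperature and the substitution of ring A is fully defined by connectivity. The two ring A oxygens emerge differentiated (a5 free, a3 benzylated), a flexibility the chosen plan lacks, although the target does not need it. It avoids dichloroacetylene and organolithium reagents (better on hazard).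
- Against it: A9 is not commercially available, and benzyl alkynyl ethers rearrange sigmatropically on mild warming. A8 combines a diazo ketone with an enol ether and needs a diazo-transfer sequence on a sensitive vinylogous ester. A four-stage cascade offers several exits, such as ketene dimerisation or trapping of the ketene by the phenol being formed. Photochemical throughput is limited. As in alternative 1, ring B is carried as A1 and must be re-oxidised to the keto acid at the end.
- Comparison: this plan spends its key step on ring A, which can be bought as 1, and leaves the harder ring B to a separate synthesis; the chosen plan does the opposite. Both are pericyclic, with two events in the chosen plan against four here. In step count the alternative is longer.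

Key step: step 9

Remarks on the chemistry:
- The target is treated as the open keto acid. Its ring-closed 3-hydroxyphthalide tautomer is the same compound in equilibrium.
- The structures of the key-step precursors and product are consistent with the target; no correction was needed.
- Two spectator groups are changed and the disconnection is not. The ester is benzyl instead of methyl, so one hydrogenolysis frees all three hydroxyl functions and no hindered ester has to be saponified next to an enolisable ketone. The silyl group is tert-butyldimethylsilyl instead of trimethylsilyl, so the diene and the cycloadduct tolerate chromatography and long heating.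

## Route

Step 1
Reactants: 1 olivetol (5-pentylbenzene-1,3-diol)
Product: 2 1,3-bis(benzyloxy)-5-pentylbenzene
Conditions: BnBr, K2CO3, DMF, rt → 50 °C
Reagents that add atoms: benzyl bromide, BrCc1ccccc1
Why: Williamson ether synthesis on both phenoxides; benzyl ethers tolerate base, n-BuLi at low temperature and heat, and are removed by hydrogenolysis at the end.

Step 2
Reactants: 2 1,3-bis(benzyloxy)-5-pentylbenzene
Product: 4 2,4-bis(benzyloxy)-6-pentylbenzaldehyde, via iminium salt 3 (not isolated)
Conditions: POCl3, DMF, 0 °C → 70 °C; then H2O, rt
Reagents that add atoms: N,N-dimethylformamide, CN(C)C=O; water, O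
Why: Vilsmeier–Haack formylation; the chloroiminium ion should attack the carbon para to one benzyloxy group and ortho to the other and to the chain, the site between the two ethers being more hindered, and water hydrolyses iminium salt 3 to the aldehyde.

Step 3
Reactants: 4 2,4-bis(benzyloxy)-6-pentylbenzaldehyde
Product: 6 2,4-bis(benzyloxy)-6-pentylphenol, via aryl formate 5 (not isolated)
Conditions: mCPBA, CH2Cl2, 0 °C → rt; aq. NaHCO3 wash; then K2CO3 (cat.), MeOH, rt, argon
Reagents that add atoms: 3-chloroperoxybenzoic acid, OOC(=O)c1cccc(Cl)c1
Why: Baeyer–Villiger (Dakin-type) oxidation; in the Criegee intermediate the electron-rich aryl group migrates in preference to hydride, and the resulting formate is methanolysed to the phenol.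

Step 4
Reactants: 6 2,4-bis(benzyloxy)-6-pentylphenol; 7 trichloroethylene
Product: 8 1,5-bis(benzyloxy)-2-{[(E)-1,2-dichloroethenyl]oxy}-3-pentylbenzene
Conditions: K2CO3, DMF, 70 °C, closed vessel, argon
Reagents that add atoms: none
Why: Base dehydrochlorinates trichloroethylene to dichloroacetylene, to which the phenoxide adds in anti fashion, the established route to aryl (E)-1,2-dichlorovinyl ethers; the hazardous alkyne exists only transiently in a closed, inert system.

Step 5
Reactants: 8 1,5-bis(benzyloxy)-2-{[(E)-1,2-dichloroethenyl]oxy}-3-pentylbenzene
Product: 11 benzyl 3-[2,4-bis(benzyloxy)-6-pentylphenoxy]prop-2-ynoate, via chloroalkynyl ether 9 (not isolated), via lithium aryloxyacetylide 10 (not isolated)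
Conditions: n-BuLi (2.2 equiv), THF, −78 °C → −40 °C; then cannulated into ClCO2Bn, THF, −78 °C → 0 °C
Reagents that add atoms: benzyl chloroformate, ClC(=O)OCc1ccccc1
Why: The first equivalent of n-BuLi effects dehydrochlorination to chloroalkyne 9 and the second a chlorine–lithium exchange to acetylide 10, which is C-acylated by the chloroformate under inverse addition; this is the standard dichlorovinyl ether to ynol ether sequence.

Step 6
Reactants: 12 pentanal
Product: 13 2-butyl-1,3-dithiane
Conditions: HS(CH2)3SH, BF3·OEt2 (cat.), CH2Cl2, 0 °C → rt
Reagents that add atoms: propane-1,3-dithiol, SCCCS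
Why: Lewis acid-catalysed dithioacetalisation of an aldehyde, which sets up Corey–Seebach umpolung of the acyl carbon.

Step 7
Reactants: 13 2-butyl-1,3-dithiane; 14 3-ethoxycyclohex-2-en-1-one
Product: 17 3-(2-butyl-1,3-dithian-2-yl)cyclohex-2-en-1-one, via 2-butyl-2-lithio-1,3-dithiane 15 (not isolated), via lithium alkoxide adduct 16 (not isolated)
Conditions: n-BuLi, THF, −30 °C; 14, −78 °C → 0 °C; then 1 M HCl, THF, rt
Reagents that add atoms: water, O
Why: Corey–Seebach lithiation and 1,2-addition to the vinylogous ester carbonyl, then acid-mediated enol ether hydrolysis and dehydration (Stork–Danheiser transposition), which moves the carbonyl to the former enol ether carbon; the dithiane is stable to dilute aqueous acid and the carbinol stereocentre of 16 is destroyed.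

Step 8
Reactants: 17 3-(2-butyl-1,3-dithian-2-yl)cyclohex-2-en-1-one
Product: 19 2-butyl-2-[3-(tert-butyldimethylsilyloxy)cyclohexa-1,3-dien-1-yl]-1,3-dithiane, via lithium dienolate 18 (not isolated)
Conditions: LiN(iPr)2, THF, −78 °C; TBSCl, DMPU, −78 °C → rt
Reagents that add atoms: tert-butyldimethylsilyl chloride, CC(C)(C)[Si](C)(C)Cl
Why: Kinetic deprotonation of a 3-substituted cyclohexenone occurs at the α' methylene and gives the cross-conjugated dienolate, which is silylated on oxygen to the 2-silyloxy-1,3-diene.

Step 9
Reactants: 11 benzyl 3-[2,4-bis(benzyloxy)-6-pentylphenoxy]prop-2-ynoate; 19 2-butyl-2-[3-(tert-butyldimethylsilyloxy)cyclohexa-1,3-dien-1-yl]-1,3-dithiane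
Product: 21 benzyl 2-[2,4-bis(benzyloxy)-6-pentylphenoxy]-6-(2-butyl-1,3-dithian-2-yl)-4-(tert-butyldimethylsilyloxy)benzoate, via bicyclo[2.2.2]octadiene adduct 20 (not isolated)
Conditions: 19 (3 equiv), BHT (cat.), neat, 175 °C, sealed tube, argon
Reagents that add atoms: none
Why: A thermal, concerted but asynchronous (4+2) cycloaddition of the silyloxydiene unit of 19 to the ester-activated alkyne of 11 should give adduct 20, which on continued heating loses its saturated two-carbon bridge as ethylene in a retro-(4+2) step made irreversible by aromatisation. The closest known reaction type is the Alder–Rickert synthesis of phenol silyl ethers from 2-silyloxycyclohexa-1,3-dienes and alkynoates. Ring B is closed intermolecularly, both new bonds (b1–b2 and b5–b6) arising in one suprafacial cycloaddition and not by an endo or exo cyclisation of a chain. No stereocentre remains: the two bridgeheads of 20 form as a racemic pair fixed by the bicycle and are erased on aromatisation. The step needs regioselectivity, which the substrates secure electronically: the diene terminus next to the silyloxy carbon has the largest HOMO coefficient (reinforced by the alkyl-type substituent at the other terminus) and the alkyne carbon β to the ester, which bears the aryloxy group, has the largest LUMO coefficient, so the silyloxy group ends para to the ester and the aryloxy group at b1. The aryl ynol ether has no β-hydrogen for retro-ene loss of ketene, the tert-butyldimethylsilyl ether withstands the heat, and excess diene compensates for the low reactivity of the push-pull alkyne and for slow thermal hydrogen shifts in the diene.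

Step 10
Reactants: 21 benzyl 2-[2,4-bis(benzyloxy)-6-pentylphenoxy]-6-(2-butyl-1,3-dithian-2-yl)-4-(tert-butyldimethylsilyloxy)benzoate
Product: 23 benzyl 2-[2,4-bis(benzyloxy)-6-pentylphenoxy]-6-(2-butyl-1,3-dithian-2-yl)-4-methoxybenzoate, via cesium phenoxide 22 (not isolated)
Conditions: CsF, MeI, DMF, rt
Reagents that add atoms: iodomethane, CI
Why: Fluoride cleaves the aryl silyl ether and the phenoxide, the only free nucleophile, is methylated in the same flask (Williamson ether synthesis); S-methylation of the dithiane is slow at room temperature.

Step 11
Reactants: 23 benzyl 2-[2,4-bis(benzyloxy)-6-pentylphenoxy]-6-(2-butyl-1,3-dithian-2-yl)-4-methoxybenzoate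
Product: 24 benzyl 2-[2,4-bis(benzyloxy)-6-pentylphenoxy]-4-methoxy-6-pentanoylbenzoate
Conditions: MeI (excess), CaCO3, aq. MeCN, 55 °C
Reagents that add atoms: water, O
Why: Alkylative dithiane hydrolysis: S-methylation turns sulfur into a leaving group, water captures the thionium ion and CaCO3 buffers the acid; the conditions are non-oxidising, so ring A and the benzyl groups should be untouched.

Step 12
Reactants: 24 benzyl 2-[2,4-bis(benzyloxy)-6-pentylphenoxy]-4-methoxy-6-pentanoylbenzoate
Product: 25 2-(2,4-dihydroxy-6-pentylphenoxy)-4-methoxy-6-pentanoylbenzoic acid (CNP0189595.0)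
Conditions: H2 (1 atm), Pd/C, EtOAc, rt, stopped after three equivalents of H2
Reagents that add atoms: none
Why: Heterogeneous hydrogenolysis of three benzylic C–O bonds (two ethers, one ester), which under neutral conditions at atmospheric pressure should be faster than reduction of the aryl ketone; the sulfur was removed in step 11.

## Compound list

1 | olivetol (5-pentylbenzene-1,3-diol) | CCCCCc1cc(O)cc(O)c1 | starting material
2 | 1,3-bis(benzyloxy)-5-pentylbenzene | CCCCCc1cc(OCc2ccccc2)cc(OCc2ccccc2)c1 | intermediate
3 | N-{[2,4-bis(benzyloxy)-6-pentylphenyl]methylidene}-N-methylmethanaminium dichlorophosphate | CCCCCc1cc(OCc2ccccc2)cc(OCc2ccccc2)c1C=[N+](C)C.[O-]P(=O)(Cl)Cl | intermediate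
4 | 2,4-bis(benzyloxy)-6-pentylbenzaldehyde | CCCCCc1cc(OCc2ccccc2)cc(OCc2ccccc2)c1C=O | intermediate
5 | 2,4-bis(benzyloxy)-6-pentylphenyl formate | CCCCCc1cc(OCc2ccccc2)cc(OCc2ccccc2)c1OC=O | intermediate
6 | 2,4-bis(benzyloxy)-6-pentylphenol | CCCCCc1cc(OCc2ccccc2)cc(OCc2ccccc2)c1O | intermediate
7 | trichloroethylene | ClC=C(Cl)Cl | starting material
8 | 1,5-bis(benzyloxy)-2-{[(E)-1,2-dichloroethenyl]oxy}-3-pentylbenzene | CCCCCc1cc(OCc2ccccc2)cc(OCc2ccccc2)c1O/C(Cl)=C\Cl | intermediate
9 | 1,5-bis(benzyloxy)-2-[(chloroethynyl)oxy]-3-pentylbenzene | CCCCCc1cc(OCc2ccccc2)cc(OCc2ccccc2)c1OC#CCl | intermediate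
10 | {[2,4-bis(benzyloxy)-6-pentylphenoxy]ethynyl}lithium | CCCCCc1cc(OCc2ccccc2)cc(OCc2ccccc2)c1OC#C[Li] | intermediate
11 | benzyl 3-[2,4-bis(benzyloxy)-6-pentylphenoxy]prop-2-ynoate | CCCCCc1cc(OCc2ccccc2)cc(OCc2ccccc2)c1OC#CC(=O)OCc1ccccc1 | intermediate
12 | pentanal | CCCCC=O | starting material
13 | 2-butyl-1,3-dithiane | CCCCC1SCCCS1 | intermediate
14 | 3-ethoxycyclohex-2-en-1-one | CCOC1=CC(=O)CCC1 | starting material
15 | 2-butyl-2-lithio-1,3-dithiane | CCCCC1([Li])SCCCS1 | intermediate
16 | lithium 1-(2-butyl-1,3-dithian-2-yl)-3-ethoxycyclohex-2-en-1-olate, racemic | CCCCC1(SCCCS1)C1(O[Li])C=C(OCC)CCC1 | intermediate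
17 | 3-(2-butyl-1,3-dithian-2-yl)cyclohex-2-en-1-one | CCCCC1(SCCCS1)C1=CC(=O)CCC1 | intermediate
18 | lithium 5-(2-butyl-1,3-dithian-2-yl)cyclohexa-1,5-dien-1-olate | CCCCC1(SCCCS1)C1=CC(O[Li])=CCC1 | intermediate
19 | 2-butyl-2-[3-(tert-butyldimethylsilyloxy)cyclohexa-1,3-dien-1-yl]-1,3-dithiane | CCCCC1(SCCCS1)C1=CC(O[Si](C)(C)C(C)(C)C)=CCC1 | intermediate
20 | benzyl 3-[2,4-bis(benzyloxy)-6-pentylphenoxy]-1-(2-butyl-1,3-dithian-2-yl)-5-(tert-butyldimethylsilyloxy)bicyclo[2.2.2]octa-2,5-diene-2-carboxylate, racemic, the two bridgeheads mutually fixed by the bicycle | CCCCC1(SCCCS1)C23CCC(C(O[Si](C)(C)C(C)(C)C)=C2)C(Oc2c(CCCCC)cc(OCc4ccccc4)cc2OCc2ccccc2)=C3C(=O)OCc1ccccc1 | intermediate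
21 | benzyl 2-[2,4-bis(benzyloxy)-6-pentylphenoxy]-6-(2-butyl-1,3-dithian-2-yl)-4-(tert-butyldimethylsilyloxy)benzoate | CCCCCc1cc(OCc2ccccc2)cc(OCc2ccccc2)c1Oc1cc(O[Si](C)(C)C(C)(C)C)cc(C2(CCCC)SCCCS2)c1C(=O)OCc1ccccc1 | intermediate
22 | cesium 4-[(benzyloxy)carbonyl]-3-[2,4-bis(benzyloxy)-6-pentylphenoxy]-5-(2-butyl-1,3-dithian-2-yl)phenolate | CCCCCc1cc(OCc2ccccc2)cc(OCc2ccccc2)c1Oc1cc([O-])cc(C2(CCCC)SCCCS2)c1C(=O)OCc1ccccc1.[Cs+] | intermediate
23 | benzyl 2-[2,4-bis(benzyloxy)-6-pentylphenoxy]-6-(2-butyl-1,3-dithian-2-yl)-4-methoxybenzoate | CCCCCc1cc(OCc2ccccc2)cc(OCc2ccccc2)c1Oc1cc(OC)cc(C2(CCCC)SCCCS2)c1C(=O)OCc1ccccc1 | intermediate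
24 | benzyl 2-[2,4-bis(benzyloxy)-6-pentylphenoxy]-4-methoxy-6-pentanoylbenzoate | CCCCCc1cc(OCc2ccccc2)cc(OCc2ccccc2)c1Oc1cc(OC)cc(C(=O)CCCC)c1C(=O)OCc1ccccc1 | intermediate
25 | 2-(2,4-dihydroxy-6-pentylphenoxy)-4-methoxy-6-pentanoylbenzoic acid | CCCCCc1cc(O)cc(O)c1Oc1cc(OC)cc(C(=O)CCCC)c1C(=O)O | target

## Step count and risks

Total step count: 12. Longest linear sequence: 9 steps (steps 1 to 5 and 9 to 12, from 1). The diene branch has 3 steps (6 to 8) before it joins at step 9.

Step 9 (key step).
- What may go wrong: the cycloaddition may be slower than thermal degradation, because the push-pull alkyne is a weak dienophile and the diene terminus that must bond to the ester-bearing carbon is crowded. Competing processes are hydrogen shifts in the diene that move the silyloxy group, loss of the silyl group, and oligomerisation of the ynoate. Steric repulsion at the dithianyl terminus could also erode the electronically preferred orientation.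
- Fallback (from 19 and 6, returning at 23): the aryl–oxygen bond is made after the ring synthesis. Benzyl 3-bromoprop-2-ynoate F1, from commercial benzyl propiolate with N-bromosuccinimide and catalytic AgNO3 in acetone, is a small and far more electrophilic alkynoate. It would be heated with 19 in toluene at about 110 to 130 °C, where the same orbital bias places bromine at b1. The adduct benzyl 3-bromo-1-(2-butyl-1,3-dithian-2-yl)-5-(tert-butyldimethylsilyloxy)bicyclo[2.2.2]octa-2,5-diene-2-carboxylate F2 should lose ethylene to give benzyl 2-bromo-6-(2-butyl-1,3-dithian-2-yl)-4-(tert-butyldimethylsilyloxy)benzoate F3. CsF and MeI in DMF would convert F3 through cesium 4-[(benzyloxy)carbonyl]-3-bromo-5-(2-butyl-1,3-dithian-2-yl)phenolate F4 into benzyl 2-bromo-6-(2-butyl-1,3-dithian-2-yl)-4-methoxybenzoate F5. An Ullmann-type ether synthesis of F5 with 6 (CuI, N,N-dimethylglycine, Cs2CO3, 1,4-dioxane, 100 °C), assisted by the ortho ester of the bromide, should then give 23.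

Step 7.
- What may go wrong: proton transfer from the α' methylene of 14 to the hindered tertiary carbanion 15 (enolisation in place of addition), which returns both partners. During the acid step, sulfur participation in the ionising carbinol could lead to a 1,2-sulfur shift.
- Fallback (from 13 through 15, returning at 17): 15 would be added at −78 °C to commercial cyclohex-2-en-1-one, whose carbonyl is much more electrophilic than that of the vinylogous ester. The adduct lithium 1-(2-butyl-1,3-dithian-2-yl)cyclohex-2-en-1-olate F6 gives on aqueous quench racemic 1-(2-butyl-1,3-dithian-2-yl)cyclohex-2-en-1-ol F7. A Dauben–Babler oxidative 1,3-transposition with [C5H5NH][CrO3Cl] in CH2Cl2 (chromate ester, allylic shift, oxidation) should then give 17 without a free cation next to sulfur.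

Step 5.
- What may go wrong: over-acylation (the acetylide attacking the first-formed ynoate or a second chloroformate), competing benzylic metalation of the benzyl ethers by n-BuLi, or incomplete chlorine–lithium exchange.
- Fallback (from 8, returning at 11): 10 is generated as before and quenched with dry CO2 to give lithium 3-[2,4-bis(benzyloxy)-6-pentylphenoxy]prop-2-ynoate F8, which cannot react a second time. After exchange of the solvent for DMF, O-alkylation with benzyl bromide should give 11.

Step 11.
- What may go wrong: slow S-alkylation of the hindered dithiane next to the ortho ester, so that hydrolysis stalls; more forcing or oxidative reagents would endanger the electron-rich ring A.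
- Fallback (from 23, returning at 24): one equivalent of mCPBA in CH2Cl2 at −78 °C oxidises one sulfur selectively to give benzyl 2-[2,4-bis(benzyloxy)-6-pentylphenoxy]-6-(2-butyl-1-oxido-1,3-dithian-2-yl)-4-methoxybenzoate F9 as a mixture of diastereomers. The activated monosulfoxide is then hydrolysed with aqueous HCl in THF at room temperature to give 24.

Step 12.
- What may go wrong: over-reduction (hydrogenation of the aryl ketone, or hydrogenolysis of the benzylic C–O bond in the ring-closed lactol tautomer of the product), or stalled debenzylation through poisoning of the catalyst by sulfur traces.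
- Fallback (from 24, ending at 25): no new compound is made (F0). BCl3 with pentamethylbenzene as benzyl cation scavenger in CH2Cl2 at −78 °C cleaves both benzyl ethers and the benzyl ester without hydrogen. The b3 methoxy group is not flanked by a carbonyl and should survive.

## Further compounds

F1 | step 9 | benzyl 3-bromoprop-2-ynoate | BrC#CC(=O)OCc1ccccc1
F2 | step 9 | benzyl 3-bromo-1-(2-butyl-1,3-dithian-2-yl)-5-(tert-butyldimethylsilyloxy)bicyclo[2.2.2]octa-2,5-diene-2-carboxylate, racemic | CCCCC1(SCCCS1)C23CCC(C(O[Si](C)(C)C(C)(C)C)=C2)C(Br)=C3C(=O)OCc1ccccc1
F3 | step 9 | benzyl 2-bromo-6-(2-butyl-1,3-dithian-2-yl)-4-(tert-butyldimethylsilyloxy)benzoate | CCCCC1(SCCCS1)c1cc(O[Si](C)(C)C(C)(C)C)cc(Br)c1C(=O)OCc1ccccc1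
F4 | step 9 | cesium 4-[(benzyloxy)carbonyl]-3-bromo-5-(2-butyl-1,3-dithian-2-yl)phenolate | [O-]c1cc(Br)c(C(=O)OCc2ccccc2)c(C2(CCCC)SCCCS2)c1.[Cs+]
F5 | step 9 | benzyl 2-bromo-6-(2-butyl-1,3-dithian-2-yl)-4-methoxybenzoate | CCCCC1(SCCCS1)c1cc(OC)cc(Br)c1C(=O)OCc1ccccc1
F6 | step 7 | lithium 1-(2-butyl-1,3-dithian-2-yl)cyclohex-2-en-1-olate, racemic | CCCCC1(SCCCS1)C1(O[Li])C=CCCC1
F7 | step 7 | 1-(2-butyl-1,3-dithian-2-yl)cyclohex-2-en-1-ol, racemic | CCCCC1(SCCCS1)C1(O)C=CCCC1
F8 | step 5 | lithium 3-[2,4-bis(benzyloxy)-6-pentylphenoxy]prop-2-ynoate | CCCCCc1cc(OCc2ccccc2)cc(OCc2ccccc2)c1OC#CC(=O)[O-].[Li+]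
F9 | step 11 | benzyl 2-[2,4-bis(benzyloxy)-6-pentylphenoxy]-6-(2-butyl-1-oxido-1,3-dithian-2-yl)-4-methoxybenzoate, mixture of diastereomers | CCCCCc1cc(OCc2ccccc2)cc(OCc2ccccc2)c1Oc1cc(OC)cc(C2(CCCC)SCCCS2=O)c1C(=O)OCc1ccccc1
F0 | step 12 | none | none
A1 | alternative 1 | 3-butyl-7-hydroxy-5-methoxyisobenzofuran-1(3H)-one, racemic | CCCCC1OC(=O)c2c(O)cc(OC)cc21
A2 | alternative 1 | dimethyl 2-[(3-butyl-5-methoxy-1-oxo-1,3-dihydroisobenzofuran-7-yl)oxy]propanedioate, racemic | COC(=O)C(Oc1cc(OC)cc2c1C(=O)OC2CCCC)C(=O)OC
A3 | alternative 1 | (E)-non-3-en-2-one | CCCCC/C=C/C(C)=O
A4 | alternative 1 | methyl 1-[(3-butyl-5-methoxy-1-oxo-1,3-dihydroisobenzofuran-7-yl)oxy]-2,4-dioxo-6-pentylcyclohexane-1-carboxylate, mixture of diastereomers | CCCCCC1CC(=O)CC(=O)C1(Oc1cc(OC)cc2c1C(=O)OC2CCCC)C(=O)OC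
A5 | alternative 2 | dimethyl (E)-3-[2,4-bis(benzyloxy)-6-pentylphenoxy]pent-2-enedioate | COC(=O)/C=C(\CC(=O)OC)Oc1c(CCCCC)cc(OCc2ccccc2)cc1OCc1ccccc1
A6 | alternative 2 | 1-(2-butyl-1,3-dioxolan-2-yl)ethan-1-one | CCCCC1(OCCO1)C(C)=O
A7 | alternative 2 | methyl 2-[2,4-bis(benzyloxy)-6-pentylphenoxy]-6-(2-butyl-1,3-dioxolan-2-yl)-4-hydroxybenzoate | CCCCCc1cc(OCc2ccccc2)cc(OCc2ccccc2)c1Oc1cc(O)cc(C2(CCCC)OCCO2)c1C(=O)OC
A8 | alternative 3 | 3-butyl-7-{[(1E)-2-(2-diazoacetyl)hept-1-en-1-yl]oxy}-5-methoxyisobenzofuran-1(3H)-one, racemic | [N-]=[N+]=CC(=O)/C(CCCCC)=C/Oc1cc(OC)cc2c1C(=O)OC2CCCC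
A9 | alternative 3 | benzyl ethynyl ether | C#COCc1ccccc1
A10 | alternative 3 | 7-[4-(benzyloxy)-2-hydroxy-6-pentylphenoxy]-3-butyl-5-methoxyisobenzofuran-1(3H)-one, racemic | CCCCCc1cc(OCc2ccccc2)cc(O)c1Oc1cc(OC)cc2c1C(=O)OC2CCCC
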